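**Retrosynthetic overview** (flavanone numbering is used for ring atoms, also in the open-chain precursors)

1. Target ⇒ its C7 MOM ether ⇒ the corresponding flavan-4-ol: C4 is carried as a carbinol and re-oxidised at the end.
2. Ring C is the only ring made. Its O1–C8a bond and the C8–prenyl bond are formed together from an acyclic (S)-1,3-diol whose ring A carries F on C8a, H on C8 and OMOM on C7: lithiation at C8, loss of LiF to the C8–C8a aryne, 6-exo attack of the carbinol oxygen on C8a, prenylation of the carbanion that reappears on C8.
3. Enabling feature: in ring A, C8 lies between the two oxygen-bearing carbons C7 and C8a. With OMOM and F on these, H-8 is the most acidic arene hydrogen, F is both director and leaving group, and the 3-oxy-aryne polarisation plus the six-membered tether send oxygen to C8a and the carbanion back to C8.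
4. The diol comes from a 2′-fluorochalcone (Claisen–Schmidt, C2–C3 bond) by Cu-catalysed enantioselective β-borylation/oxidation (sets C2 as S) and NaBH4 reduction.
5. Ring A, ring B and the dimethyldihydropyran ring fused to ring B are bought intact in the two building blocks.

Key step: step 5

Assumption: 2,2-dimethylchromane-6-carbaldehyde is treated as a catalogue building block.

**Route**

Step 1
Reactants: 1 1-(2-fluoro-4-hydroxyphenyl)ethanone
Product: 2 1-[2-fluoro-4-(methoxymethoxy)phenyl]ethanone
Conditions: MOMCl (1.3 equiv), i-Pr2NEt (1.6 equiv), CH2Cl2, 0 °C → rt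
Reagents that add atoms: chloromethyl methyl ether (MOMCl), COCCl
Why: Williamson-type O-alkylation of the acidic para-acyl phenol gives a MOM ether that is stable to base, hydride and organolithium and later serves as the ortho-directing group of step 5.

Step 2
Reactants: 2 1-[2-fluoro-4-(methoxymethoxy)phenyl]ethanone; 3 2,2-dimethylchromane-6-carbaldehyde
Product: 4 (E)-3-(2,2-dimethylchroman-6-yl)-1-[2-fluoro-4-(methoxymethoxy)phenyl]prop-2-en-1-one
Conditions: KOH (aq), EtOH, 0 °C → rt
Reagents that add atoms: none
Why: Claisen–Schmidt condensation (aldol addition, then E1cB dehydration) of a methyl ketone with a non-enolisable aldehyde should give the conjugated E-enone, and the ortho fluorine, deactivated by the para OMOM group, is expected to survive hydroxide at room temperature.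

Step 3
Reactants: 4 (E)-3-(2,2-dimethylchroman-6-yl)-1-[2-fluoro-4-(methoxymethoxy)phenyl]prop-2-en-1-one
Product: 6 (3S)-3-(2,2-dimethylchroman-6-yl)-1-[2-fluoro-4-(methoxymethoxy)phenyl]-3-hydroxypropan-1-one, via (S)-β-boryl ketone 5 (not isolated)
Conditions: CuCl (3 mol %), NaOt-Bu (6 mol %), (R)-1-[(S_p)-2-(diphenylphosphino)ferrocenyl]ethyldicyclohexylphosphine (3 mol %), B2pin2 (1.1 equiv), MeOH (2 equiv), THF, rt; then NaBO3·4H2O, THF/H2O, rt
Reagents that add atoms: bis(pinacolato)diboron, CC1(C)OB(OC1(C)C)B1OC(C)(C)C(C)(C)O1 (boron of 5 only); sodium perborate (NaBO3, used as the tetrahydrate), [Na+].[O-]OB=O (the new oxygen of 6)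
Why: Copper-catalysed enantioselective conjugate borylation of a chalcone followed by stereoretentive C–B oxidation sets C2 by catalyst control, the ligand–Cu–Bpin complex being expected to add boron to the enone face that leads to the S carbinol; the sense is to be confirmed by Mosher analysis on the first run and the equally available (S,R_p) ligand used should the opposite face be attacked.

Step 4
Reactants: 6 (3S)-3-(2,2-dimethylchroman-6-yl)-1-[2-fluoro-4-(methoxymethoxy)phenyl]-3-hydroxypropan-1-one
Product: 7 (1RS,3S)-3-(2,2-dimethylchroman-6-yl)-1-[2-fluoro-4-(methoxymethoxy)phenyl]propane-1,3-diol (both C1 epimers)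
Conditions: NaBH4, MeOH, 0 °C
Reagents that add atoms: none
Why: Borohydride 1,2-reduction of the aryl ketone removes the enolisable carbonyl before the organolithium stage; the new carbinol centre (future C4) is deliberately left uncontrolled because step 6 returns it to a ketone, and the S centre is not touched.

Step 5
Reactants: 7 (1RS,3S)-3-(2,2-dimethylchroman-6-yl)-1-[2-fluoro-4-(methoxymethoxy)phenyl]propane-1,3-diol
Product: 11 (2S,4RS)-2-(2,2-dimethylchroman-6-yl)-7-(methoxymethoxy)-8-(3-methylbut-2-en-1-yl)chroman-4-ol, via trilithiated fluoroarene 8 (not isolated), via aryne 9 (not isolated), via 8-lithiochroman-4-olate 10 (not isolated)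
Conditions: n-BuLi (3.05 equiv), THF (0.02 M), −78 °C; warm to −10 °C; recool to −78 °C, CuBr·SMe2 (1.1 equiv), prenyl bromide (2 equiv), → 0 °C; aq NH4Cl
Reagents that add atoms: 1-bromo-3-methylbut-2-ene (prenyl bromide), CC(C)=CCBr
Why: Proposed new method: n-BuLi first makes the dilithium diolate and then removes H-8, the only arene hydrogen flanked by F and OMOM, to give 8; on warming, 8 loses LiF to the C8–C8a aryne 9, the alkoxide on the carbinol carbon that bears ring B (future O1) adds to C8a in a 6-exo-dig closure of ring C to give aryllithium 10 with the carbanion back on C8, and 10 is transmetalated with CuBr·SMe2 and alkylated at the primary carbon of prenyl bromide. The closest known reaction types are the aryne relay of m-terphenyl synthesis (ortho-metalated haloarene, aryne, nucleophile addition, electrophilic quench of the regenerated arylmetal), intramolecular aryne cyclisations of tethered nitrogen and carbon nucleophiles followed by electrophile trapping, ring closures of oxygen nucleophiles onto arynes, and copper-mediated prenylation of 2,6-dioxygenated aryllithiums; what is new is a tethered lithium alkoxide as the nucleophile inside such a relay. No stereocentre is created: C2 keeps its S configuration because its C–O bond is never broken, and the uncontrolled C4 carbinol is erased in step 6. The regioselectivity that is needed (oxygen to C8a, carbon electrophile to C8) is secured threefold by the substrate: the 3-oxy-aryne polarisation caused by OMOM on C7 directs nucleophiles to the distal carbon C8a, only attack at C8a gives an unstrained six-membered ring, and the C4 alkoxide can reach neither aryne carbon. The carbinol oxidation level at C4 keeps an enolisable ketone out of the organolithium stage, where its chelated enolate would hold ring A trans to the carbinol oxygen and block the closure.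

Step 6
Reactants: 11 (2S,4RS)-2-(2,2-dimethylchroman-6-yl)-7-(methoxymethoxy)-8-(3-methylbut-2-en-1-yl)chroman-4-ol
Product: 12 (2S)-2-(2,2-dimethylchroman-6-yl)-7-(methoxymethoxy)-8-(3-methylbut-2-en-1-yl)chroman-4-one
Conditions: Dess–Martin periodinane (1.3 equiv), CH2Cl2, 0 °C → rt
Reagents that add atoms: none
Why: Dess–Martin oxidation of the secondary benzylic alcohol converges both C4 epimers on one ketone under non-basic conditions, so the C2 centre, which could only be lost through base-induced ring opening, is kept, and the prenyl alkene and MOM ether are inert to the periodinane.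

Step 7
Reactants: 12 (2S)-2-(2,2-dimethylchroman-6-yl)-7-(methoxymethoxy)-8-(3-methylbut-2-en-1-yl)chroman-4-one
Product: 13 euchrenone a17, (2S)-2-(2,2-dimethylchroman-6-yl)-7-hydroxy-8-(3-methylbut-2-en-1-yl)chroman-4-one
Conditions: 3 M HCl (aq), MeOH, 40 °C, short reaction time
Reagents that add atoms: none
Why: Acid-catalysed acetal exchange of the aryl MOM ether with methanol frees the C7 phenol under conditions that prenylated flavanones of this type normally tolerate when time and temperature are kept low, and C2 is not epimerised by dilute acid.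

**Compound list**

1 | 1-(2-fluoro-4-hydroxyphenyl)ethanone | CC(=O)c1ccc(O)cc1F | starting material
2 | 1-[2-fluoro-4-(methoxymethoxy)phenyl]ethanone | CC(=O)c1ccc(OCOC)cc1F | intermediate
3 | 2,2-dimethylchromane-6-carbaldehyde | O=Cc1ccc2OC(C)(C)CCc2c1 | starting material
4 | (E)-3-(2,2-dimethylchroman-6-yl)-1-[2-fluoro-4-(methoxymethoxy)phenyl]prop-2-en-1-one | COCOc1ccc(C(=O)/C=C/c2ccc3OC(C)(C)CCc3c2)c(F)c1 | intermediate
5 | (3S)-3-(2,2-dimethylchroman-6-yl)-1-[2-fluoro-4-(methoxymethoxy)phenyl]-3-(4,4,5,5-tetramethyl-1,3,2-dioxaborolan-2-yl)propan-1-one | COCOc1ccc(C(=O)C[C@H](B2OC(C)(C)C(C)(C)O2)c2ccc3OC(C)(C)CCc3c2)c(F)c1 | intermediate (not isolated)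
6 | (3S)-3-(2,2-dimethylchroman-6-yl)-1-[2-fluoro-4-(methoxymethoxy)phenyl]-3-hydroxypropan-1-one | COCOc1ccc(C(=O)C[C@H](O)c2ccc3OC(C)(C)CCc3c2)c(F)c1 | intermediate
7 | (1RS,3S)-3-(2,2-dimethylchroman-6-yl)-1-[2-fluoro-4-(methoxymethoxy)phenyl]propane-1,3-diol, both C1 epimers | COCOc1ccc(C(O)C[C@H](O)c2ccc3OC(C)(C)CCc3c2)c(F)c1 | intermediate
8 | dilithium diolate of 7 lithiated at the arene carbon between F and OMOM (future C8) | COCOc1ccc(C(O[Li])C[C@H](O[Li])c2ccc3OC(C)(C)CCc3c2)c(F)c1[Li] | intermediate (not isolated)
9 | dilithium diolate of the 3-(methoxymethoxy)aryne, triple bond between future C8 and C8a | COCOC1=CC=C(C(O[Li])C[C@H](O[Li])c2ccc3OC(C)(C)CCc3c2)C#C1 | intermediate (not isolated)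
10 | lithium (2S,4RS)-2-(2,2-dimethylchroman-6-yl)-8-lithio-7-(methoxymethoxy)chroman-4-olate | [Li]c1c(OCOC)ccc2c1O[C@H](c1ccc3c(c1)CCC(C)(C)O3)CC2O[Li] | intermediate (not isolated)
11 | (2S,4RS)-2-(2,2-dimethylchroman-6-yl)-7-(methoxymethoxy)-8-(3-methylbut-2-en-1-yl)chroman-4-ol | CC(C)=CCc1c(OCOC)ccc2c1O[C@H](c1ccc3c(c1)CCC(C)(C)O3)CC2O | intermediate
12 | (2S)-2-(2,2-dimethylchroman-6-yl)-7-(methoxymethoxy)-8-(3-methylbut-2-en-1-yl)chroman-4-one | CC(C)=CCc1c(OCOC)ccc2c1O[C@H](c1ccc3c(c1)CCC(C)(C)O3)CC2=O | intermediate
13 | euchrenone a17, (2S)-2-(2,2-dimethylchroman-6-yl)-7-hydroxy-8-(3-methylbut-2-en-1-yl)chroman-4-one | CC(C)=CCc1c(O)ccc2c1O[C@H](c1ccc3c(c1)CCC(C)(C)O3)CC2=O | target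

**Step count and risks**

Total step count: 7. Longest linear sequence: 7 steps (from 1).

Steps most likely to fail:

Step 5 (Proposed new method). The aggregated lithium alkoxide may capture the aryne too slowly. Intermolecular attack of a second aryllithium on the aryne, hydride transfer from the carbinol C–H to the aryne, or addition of residual n-BuLi would then take over. Incomplete lithiation would leave starting diol. Fallback with known chemistry, setting out from 7 and returning at 11: KOt-Bu (2.5 equiv) in DMF at 80 °C closes ring C by intramolecular SNAr of the potassium alkoxide on the fluoroarene, a 6-exo addition–elimination that needs no carbanion, to give (2S,4RS)-2-(2,2-dimethylchroman-6-yl)-7-(methoxymethoxy)chroman-4-ol F1. Directed ortho-metalation of F1 with n-BuLi (2.2 equiv, THF, −78 → 0 °C) at C8, now flanked by O1 and OMOM, followed by CuBr·SMe2 and prenyl bromide, then gives 11. The two bond formations are thus done in two separate operations instead of one relay.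

Step 3. Facial selectivity in the borylation of the ortho-fluoro, electron-rich chalcone may be insufficient or inverted, and the aldol may dehydrate back to the chalcone during the basic perborate stage. Fallback, setting out from 2 and 3 and returning at 7: the lithium enolate of 2 (LiN(SiMe3)2, THF, −78 °C) is added to 3 to give racemic 3-(2,2-dimethylchroman-6-yl)-1-[2-fluoro-4-(methoxymethoxy)phenyl]-3-hydroxypropan-1-one F2. Dess–Martin oxidation gives 1-(2,2-dimethylchroman-6-yl)-3-[2-fluoro-4-(methoxymethoxy)phenyl]propane-1,3-dione F3. Noyori transfer hydrogenation of both carbonyl groups with RuCl[(S,S)-TsDPEN](p-cymene) in HCO2H/Et3N, which delivers hydride in the same sense as for acetophenone, gives (1S,3S)-3-(2,2-dimethylchroman-6-yl)-1-[2-fluoro-4-(methoxymethoxy)phenyl]propane-1,3-diol F4. F4 is the 1S epimer contained in 7 and is taken into step 5 in place of 7. The stereocentre is then set by ketone reduction instead of conjugate addition.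

Step 7. The freed C7 phenol may add to the prenyl double bond under acid catalysis (closure of a dimethyldihydropyran ring on ring A), and acid-promoted opening of ring C would erode C2. Fallback, setting out from 12 and returning at 13: instead of Brønsted-acid solvolysis the MOM group is exchanged for a silyl group. TMSOTf and 2,2′-bipyridyl in CH2Cl2 at 0 °C transfer the methoxymethyl group to the bipyridine and give (2S)-2-(2,2-dimethylchroman-6-yl)-8-(3-methylbut-2-en-1-yl)-7-(trimethylsilyloxy)chroman-4-one F5. F5 is hydrolysed by water at room temperature to 13.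

Further compounds
F1 | step 5 | (2S,4RS)-2-(2,2-dimethylchroman-6-yl)-7-(methoxymethoxy)chroman-4-ol | COCOc1ccc2c(c1)O[C@H](c1ccc3c(c1)CCC(C)(C)O3)CC2O
F2 | step 3 | racemic 3-(2,2-dimethylchroman-6-yl)-1-[2-fluoro-4-(methoxymethoxy)phenyl]-3-hydroxypropan-1-one | COCOc1ccc(C(=O)CC(O)c2ccc3OC(C)(C)CCc3c2)c(F)c1
F3 | step 3 | 1-(2,2-dimethylchroman-6-yl)-3-[2-fluoro-4-(methoxymethoxy)phenyl]propane-1,3-dione | COCOc1ccc(C(=O)CC(=O)c2ccc3OC(C)(C)CCc3c2)c(F)c1
F4 | step 3 | (1S,3S)-3-(2,2-dimethylchroman-6-yl)-1-[2-fluoro-4-(methoxymethoxy)phenyl]propane-1,3-diol | COCOc1ccc([C@@H](O)C[C@H](O)c2ccc3OC(C)(C)CCc3c2)c(F)c1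
F5 | step 7 | (2S)-2-(2,2-dimethylchroman-6-yl)-8-(3-methylbut-2-en-1-yl)-7-(trimethylsilyloxy)chroman-4-one | CC(C)=CCc1c(O[Si](C)(C)C)ccc2c1O[C@H](c1ccc3c(c1)CCC(C)(C)O3)CC2=O
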